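**Plan**

- Retrosynthesis: the myristate C–O bond is cut with inversion (Mitsunobu), the carbinol oxygen on the exocyclic carbon C1' is traded for silicon (Fleming–Tamao, retention), and the oxolane is then opened at two bonds at once, C3–C4 and O1–C5, to (S)-2-(benzyloxy)heptanal and an α-branched allylsilane.
- Forward: the aldehyde (2 steps) and the allylsilane (4 steps) are joined in a SnCl4-mediated formal [3+2] annulation that builds the only ring in one operation; PMB protection, Si→OH exchange, invertive esterification and PMB removal finish the route.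
- Enabling feature (ring numbered O1, C2 pentyl, C3 hydroxyl, C4, C5): O1 on C2 next to the free hydroxyl on C3 is a masked α-oxy aldehyde. C4H2–C5H, flanked by the oxygenated exocyclic C1', is a masked allylsilane C=C whose silicon (later oxygen) stabilises positive charge at C5.
- Stereochemistry: C2 comes from (S)-oct-1-en-3-ol; C3 from chelation control; C5 from the silicon-bearing stereocentre (anti SE2' attack and anti capture), which is set by copper-catalysed asymmetric allylic silylation; C1' by retentive oxidation followed by invertive esterification.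

Key step: step 7

Assumption: (S)-oct-1-en-3-ol is bought as the single enantiomer (it is also the unreacted enantiomer in lipase acylation of the cheap racemate).

**Route**

Step 1
Reactants: 1 (S)-oct-1-en-3-ol
Product: 2 (S)-3-(benzyloxy)oct-1-ene
Conditions: NaH, BnBr, Bu4NI (cat.), THF, 0 °C → rt
Reagents that add atoms: benzyl bromide, BrCc1ccccc1
Why: Williamson etherification of the secondary alkoxide with benzyl bromide, which leaves the carbinol stereocentre (the future C2) untouched.

Step 2
Reactants: 2 (S)-3-(benzyloxy)oct-1-ene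
Product: 4 (S)-2-(benzyloxy)heptanal, via ozonide 3 (not isolated)
Conditions: O3, CH2Cl2, −78 °C; then Me2S, −78 °C → rt; used crude
Reagents that add atoms: ozone, O=[O+][O-]
Why: Ozonolysis of the terminal alkene (Criegee mechanism) with reductive work-up should give the α-benzyloxy aldehyde without touching the stereocentre, and immediate use of the crude aldehyde limits epimerisation.

Step 3
Reactants: 5 prop-2-yn-1-ol; 6 9-bromonon-1-ene
Product: 7 dodec-11-en-2-yn-1-ol
Conditions: 5 (2 equiv), n-BuLi (4 equiv), THF–DMPU, −78 → 0 °C; then 6, 0 °C → rt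
Reagents that add atoms: none
Why: C-alkylation of the propargyl alcohol dianion, whose acetylide carbon is far more nucleophilic than the alkoxide, by SN2 displacement at the primary bromide.

Step 4
Reactants: 7 dodec-11-en-2-yn-1-ol
Product: 8 (E)-dodeca-2,11-dien-1-ol
Conditions: LiAlH4, THF, 0 °C → reflux; aqueous NaOH work-up
Reagents that add atoms: none
Why: Hydroxyl-directed trans-hydroalumination of the propargylic alcohol should give only the E-allylic alcohol, while the isolated terminal alkene is inert to LiAlH4.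

Step 5
Reactants: 8 (E)-dodeca-2,11-dien-1-ol
Product: 9 diethyl (E)-dodeca-2,11-dien-1-yl phosphate
Conditions: ClP(O)(OEt)2, Et3N, DMAP (cat.), CH2Cl2, 0 °C
Reagents that add atoms: diethyl chlorophosphate, CCOP(=O)(Cl)OCC
Why: Phosphorylation of the primary allylic alcohol installs the leaving group required for copper-catalysed allylic substitution.

Step 6
Reactants: 9 diethyl (E)-dodeca-2,11-dien-1-yl phosphate
Product: 10 [(3S)-dodeca-1,11-dien-3-yl]dimethyl(phenyl)silane
Conditions: PhMe2Si–Bpin, CuCl (5 mol %), chiral N-heterocyclic carbene ligand (from its azolium salt, enantiomer giving the S product), NaOMe, THF, 0 °C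
Reagents that add atoms: 2-[dimethyl(phenyl)silyl]-4,4,5,5-tetramethyl-1,3,2-dioxaborolane, C[Si](C)(c1ccccc1)B1OC(C)(C)C(C)(C)O1
Why: Copper-catalysed enantioselective γ-selective allylic substitution (SN2') by a silylcopper species formed through Si–B transmetalation should give the branched α-chiral allylsilane, the chiral carbene ligand on copper setting the silicon-bearing stereocentre as S.

Step 7
Reactants: 4 (S)-2-(benzyloxy)heptanal; 10 [(3S)-dodeca-1,11-dien-3-yl]dimethyl(phenyl)silane
Product: 13 (2S,3S,5R)-5-{(1S)-1-[dimethyl(phenyl)silyl]dec-9-en-1-yl}-2-pentyloxolan-3-ol, via tin-bound beta-silyl cation 11 (not isolated), via O-benzyl oxonium ion 12 (not isolated)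
Conditions: SnCl4 (1.05 equiv), CH2Cl2, −78 °C (4 precomplexed, then 10), −78 → −40 °C; aq. NaHCO3
Reagents that add atoms: none
Why: Proposed new method: SnCl4 binds the aldehyde oxygen and the benzyl ether oxygen of 4 as a five-membered Cram chelate, the terminal CH2 of allylsilane 10 attacks the aldehyde carbon anti to silicon (SE2') on the chelate face opposite the pentyl group to give the siliranium-like cation 11, and the ether oxygen, once released from tin, captures the cationic carbon anti to silicon to give oxonium ion 12, which loses benzyl to chloride. The closest known reaction types are the Lewis acid-mediated formal [3+2] annulation of α-silyloxy aldehydes with achiral allylsilanes to 5-(silylmethyl)oxolan-3-ols and the chelation-controlled Hosomi–Sakurai addition to α-benzyloxy aldehydes; new here are the α-branched enantioenriched allylsilane and the benzyl ether as the ring-closing oxygen. The one ring formed (oxolane O1–C2–C3–C4–C5) closes in the 5-exo-tet mode by opening of the siliranium ion at its ring-side carbon. C3 (S) is set by the chelate (2,3-syn), C5 (R) by the silicon-bearing stereocentre through its H-inside conformer and anti attack of both the aldehyde and the oxygen, and the C–Si centre is carried through unchanged, so the aldehyde face and the alkene face are fixed by separate elements. The step needs ring closure to outrun chloride-induced desilylation to the open-chain E-homoallylic alcohol and five-ring capture to outrun 1,2-silyl shift with six-ring capture, which the hindered PhMe2Si group, the low temperature and the ether oxygen placed four atoms from the cation should secure. The chelate should also hold the alkene antiperiplanar to the carbonyl with the silyl-bearing carbon over the formyl hydrogen, the arrangement that leads to the required 3,5-trans ring.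

Step 8
Reactants: 13 (2S,3S,5R)-5-{(1S)-1-[dimethyl(phenyl)silyl]dec-9-en-1-yl}-2-pentyloxolan-3-ol
Product: 14 {(1S)-1-[(2R,4S,5S)-4-[(4-methoxybenzyl)oxy]-5-pentyloxolan-2-yl]dec-9-en-1-yl}dimethyl(phenyl)silane
Conditions: NaH, PMBCl, Bu4NI (cat.), DMF, 0 °C → rt
Reagents that add atoms: 4-methoxybenzyl chloride, COc1ccc(CCl)cc1
Why: Williamson etherification masks the ring hydroxyl so that only the later C1' hydroxyl can be esterified, and the C–Si bond and β-silyl ether are stable to NaH.

Step 9
Reactants: 14 {(1S)-1-[(2R,4S,5S)-4-[(4-methoxybenzyl)oxy]-5-pentyloxolan-2-yl]dec-9-en-1-yl}dimethyl(phenyl)silane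
Product: 15 (1S)-1-[(2R,4S,5S)-4-[(4-methoxybenzyl)oxy]-5-pentyloxolan-2-yl]dec-9-en-1-ol
Conditions: t-BuOOH, KH, NMP, 0 °C → rt; then Bu4NF, 70 °C
Reagents that add atoms: tert-butyl hydroperoxide, CC(C)(C)OO
Why: Fleming–Tamao oxidation in its one-pot basic peroxide/fluoride form, in which the peroxide anion adds to fluoride-activated silicon and C1' migrates from silicon to oxygen with retention, should give the (1S) carbinol while the non-acidic, non-electrophilic conditions spare the terminal alkene and the PMB ether.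

Step 10
Reactants: 15 (1S)-1-[(2R,4S,5S)-4-[(4-methoxybenzyl)oxy]-5-pentyloxolan-2-yl]dec-9-en-1-ol; 16 tetradecanoic acid
Product: 17 (1R)-1-[(2R,4S,5S)-4-[(4-methoxybenzyl)oxy]-5-pentyloxolan-2-yl]dec-9-en-1-yl tetradecanoate
Conditions: PPh3, DIAD, THF, 0 °C → rt
Reagents that add atoms: none
Why: Mitsunobu esterification displaces the phosphorus-activated secondary alcohol by the carboxylate in an SN2 step with inversion, so the ester is installed and C1' is corrected from S to the required R in one operation.

Step 11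
Reactants: 17 (1R)-1-[(2R,4S,5S)-4-[(4-methoxybenzyl)oxy]-5-pentyloxolan-2-yl]dec-9-en-1-yl tetradecanoate
Product: 18 (1R)-1-[(2R,4S,5S)-4-hydroxy-5-pentyloxolan-2-yl]dec-9-en-1-yl tetradecanoate (CNP0191164.1)
Conditions: DDQ, CH2Cl2–aqueous pH 7 buffer, 0 °C → rt
Reagents that add atoms: none
Why: Oxidative cleavage of the PMB ether by DDQ (benzylic hydride abstraction, then hydrolysis of the hemiacetal) should free the ring hydroxyl without affecting the ester, the terminal alkene or any stereocentre.

**Compound list**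

1 | (S)-oct-1-en-3-ol | C=C[C@H](CCCCC)O | starting material
2 | (S)-3-(benzyloxy)oct-1-ene | C=C[C@H](CCCCC)OCc1ccccc1 | intermediate
3 | 3-[(1S)-1-(benzyloxy)hexyl]-1,2,4-trioxolane (ozonide, not isolated) | CCCCC[C@H](OCc1ccccc1)C1OCOO1 | intermediate
4 | (S)-2-(benzyloxy)heptanal | CCCCC[C@H](OCc1ccccc1)C=O | intermediate
5 | prop-2-yn-1-ol | C#CCO | starting material
6 | 9-bromonon-1-ene | C=CCCCCCCCBr | starting material
7 | dodec-11-en-2-yn-1-ol | C=CCCCCCCCC#CCO | intermediate
8 | (E)-dodeca-2,11-dien-1-ol | C=CCCCCCCC/C=C/CO | intermediate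
9 | diethyl (E)-dodeca-2,11-dien-1-yl phosphate | C=CCCCCCCC/C=C/COP(=O)(OCC)OCC | intermediate
10 | [(3S)-dodeca-1,11-dien-3-yl]dimethyl(phenyl)silane | C=C[C@@H]([Si](C)(C)c1ccccc1)CCCCCCCC=C | intermediate
11 | open-chain β-silyl carbocation after C3–C4 bond formation, as trichlorotin alkoxide with chloride counter-ion (not isolated) | C=CCCCCCCC[C@H]([Si](C)(C)c1ccccc1)[CH+]C[C@H](O[Sn](Cl)(Cl)Cl)[C@H](CCCCC)OCc1ccccc1.[Cl-] | intermediate
12 | O-benzyl oxolanium ion after O1–C5 bond formation, as trichlorotin alkoxide with chloride counter-ion (not isolated) | C=CCCCCCCC[C@H]([Si](C)(C)c1ccccc1)[C@H]1C[C@H](O[Sn](Cl)(Cl)Cl)[C@H](CCCCC)[O+]1Cc1ccccc1.[Cl-] | intermediate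
13 | (2S,3S,5R)-5-{(1S)-1-[dimethyl(phenyl)silyl]dec-9-en-1-yl}-2-pentyloxolan-3-ol | C=CCCCCCCC[C@H]([Si](C)(C)c1ccccc1)[C@H]1C[C@H](O)[C@H](CCCCC)O1 | intermediate
14 | {(1S)-1-[(2R,4S,5S)-4-[(4-methoxybenzyl)oxy]-5-pentyloxolan-2-yl]dec-9-en-1-yl}dimethyl(phenyl)silane | C=CCCCCCCC[C@H]([Si](C)(C)c1ccccc1)[C@H]1C[C@H](OCc2ccc(OC)cc2)[C@H](CCCCC)O1 | intermediate
15 | (1S)-1-[(2R,4S,5S)-4-[(4-methoxybenzyl)oxy]-5-pentyloxolan-2-yl]dec-9-en-1-ol | C=CCCCCCCC[C@H](O)[C@H]1C[C@H](OCc2ccc(OC)cc2)[C@H](CCCCC)O1 | intermediate
16 | tetradecanoic acid (myristic acid) | CCCCCCCCCCCCCC(=O)O | starting material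
17 | (1R)-1-[(2R,4S,5S)-4-[(4-methoxybenzyl)oxy]-5-pentyloxolan-2-yl]dec-9-en-1-yl tetradecanoate | C=CCCCCCCC[C@@H](OC(=O)CCCCCCCCCCCCC)[C@H]1C[C@H](OCc2ccc(OC)cc2)[C@H](CCCCC)O1 | intermediate
18 | (1R)-1-[(2R,4S,5S)-4-hydroxy-5-pentyloxolan-2-yl]dec-9-en-1-yl tetradecanoate | C=CCCCCCCC[C@@H](OC(=O)CCCCCCCCCCCCC)[C@H]1C[C@H](O)[C@H](CCCCC)O1 | target

**Totals and risks**

Total step count: 11. Longest linear sequence: 9 steps (steps 3 to 11).

Steps most likely to fail:

1. Step 7 (Proposed new method). Chloride may desilylate the β-silyl cation before the ether oxygen closes the ring, a 1,2-silyl shift may lead to six-ring capture, or facial control may erode if the chelate is lost or the silane reacts through its minor conformer. Fallback with known chemistry, setting out from 4 and 10 and returning at 15: the two bond formations are separated. A chelation-controlled Hosomi–Sakurai reaction (TiCl4, CH2Cl2, −78 °C) should give (6S,7S,9E)-6-(benzyloxy)nonadeca-9,18-dien-7-ol F1. Its hydroxyl is protected (NaH, PMBCl, DMF) to give 1-({[(6S,7S,9E)-6-(benzyloxy)nonadeca-9,18-dien-7-yl]oxy}methyl)-4-methoxybenzene F2. Shi epoxidation of the internal E-alkene (KHSO5, K2CO3, MeCN–dimethoxymethane–buffer, 0 °C) follows, with the ketone enantiomer that delivers the (S,S)-epoxide (expected to be the L-fructose series); the terminal alkene reacts much more slowly. This gives (2S,3S)-2-{(2S,3S)-3-(benzyloxy)-2-[(4-methoxybenzyl)oxy]octyl}-3-(non-8-en-1-yl)oxirane F3. BF3·OEt2 (CH2Cl2, −78 °C) then triggers 5-exo opening of the epoxide by the benzyl ether oxygen with inversion and loss of benzyl, giving 15 directly.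

2. Step 9. Fluoride or base may trigger β-elimination across the Si–C1'–C5–O1 unit (ring opening) instead of migration of carbon to oxygen, or oxidation may stall at the hindered secondary silicon centre. Fallback setting out from 14 and returning at 15: the elimination is used on purpose. BF3·OEt2 (CH2Cl2, −20 °C) should effect anti Peterson-type ring opening to (6S,7S,9E)-7-[(4-methoxybenzyl)oxy]nonadeca-9,18-dien-6-ol F4. Shi epoxidation as above gives (2S,3S)-2-[(4-methoxybenzyl)oxy]-1-[(2S,3S)-3-(non-8-en-1-yl)oxiran-2-yl]octan-3-ol F5. Camphorsulfonic acid (cat., CH2Cl2) then closes the oxolane by 5-exo attack of the free hydroxyl with inversion, giving 15.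

3. Step 10. Activation of the hindered carbinol by the weakly acidic fatty acid may be slow, so that elimination or participation of the ring oxygen (retention, ring expansion) competes with SN2 inversion. Fallback setting out from 15 and returning at 17: oxidation with Dess–Martin periodinane (NaHCO3, CH2Cl2) gives 1-{(2R,4S,5S)-4-[(4-methoxybenzyl)oxy]-5-pentyloxolan-2-yl}dec-9-en-1-one F6. Felkin–Anh reduction with LiBH(s-Bu)3 (THF, −78 °C), hydride adding anti to the ring C–O bond, should give the threo alcohol (1R)-1-{(2R,4S,5S)-4-[(4-methoxybenzyl)oxy]-5-pentyloxolan-2-yl}dec-9-en-1-ol F7. Acylation with tetradecanoyl chloride (pyridine, DMAP, CH2Cl2) gives 17.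

**Further compounds**

F1 | step 7 | (6S,7S,9E)-6-(benzyloxy)nonadeca-9,18-dien-7-ol | C=CCCCCCCC/C=C/C[C@H](O)[C@H](CCCCC)OCc1ccccc1
F2 | step 7 | 1-({[(6S,7S,9E)-6-(benzyloxy)nonadeca-9,18-dien-7-yl]oxy}methyl)-4-methoxybenzene | C=CCCCCCCC/C=C/C[C@H](OCc1ccc(OC)cc1)[C@H](CCCCC)OCc1ccccc1
F3 | step 7 | (2S,3S)-2-{(2S,3S)-3-(benzyloxy)-2-[(4-methoxybenzyl)oxy]octyl}-3-(non-8-en-1-yl)oxirane | C=CCCCCCCC[C@@H]1O[C@H]1C[C@H](OCc1ccc(OC)cc1)[C@H](CCCCC)OCc1ccccc1
F4 | step 9 | (6S,7S,9E)-7-[(4-methoxybenzyl)oxy]nonadeca-9,18-dien-6-ol | C=CCCCCCCC/C=C/C[C@H](OCc1ccc(OC)cc1)[C@H](CCCCC)O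
F5 | step 9 | (2S,3S)-2-[(4-methoxybenzyl)oxy]-1-[(2S,3S)-3-(non-8-en-1-yl)oxiran-2-yl]octan-3-ol | C=CCCCCCCC[C@@H]1O[C@H]1C[C@H](OCc1ccc(OC)cc1)[C@H](CCCCC)O
F6 | step 10 | 1-{(2R,4S,5S)-4-[(4-methoxybenzyl)oxy]-5-pentyloxolan-2-yl}dec-9-en-1-one | C=CCCCCCCCC(=O)[C@H]1C[C@H](OCc2ccc(OC)cc2)[C@H](CCCCC)O1
F7 | step 10 | (1R)-1-{(2R,4S,5S)-4-[(4-methoxybenzyl)oxy]-5-pentyloxolan-2-yl}dec-9-en-1-ol | C=CCCCCCCC[C@@H](O)[C@H]1C[C@H](OCc2ccc(OC)cc2)[C@H](CCCCC)O1
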